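**Retrosynthetic overview**
1. The C2–O1 bond of the pyran ring is disconnected last: the target is the ring-closed isomer of 2-geranylgeranyl-6-methyl-1,4-benzoquinone (tautomerisation to a vinyl ortho-quinone methide, then oxa-6π closure).
2. The quinone comes from para-oxygenation of 2-geranylgeranyl-6-methylphenol.
3. That phenol comes from ortho-C-allylation of o-cresol with all-E geranylgeranyl bromide, made from geranylgeraniol.
4. Ring order: the benzene ring is bought (o-cresol); the 2H-pyran ring is the only ring formed, in the final step, which also sets the single stereocentre (C2, S).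

Assumptions: all-E geranylgeraniol is bought as a single geometric isomer; in step 4 whichever catalyst pseudoenantiomer gives the (S) product is taken, with the sense to be verified against resolved material.

**Step 1**
Reactants: 1 (2E,6E,10E)-3,7,11,15-tetramethylhexadeca-2,6,10,14-tetraen-1-ol (all-E geranylgeraniol)
Product: 2 (2E,6E,10E)-1-bromo-3,7,11,15-tetramethylhexadeca-2,6,10,14-tetraene (geranylgeranyl bromide)
Conditions: PBr3 (0.4 equiv), Et2O, −10 → 0 °C, 30 min; used crude at once
Reagents that add atoms: phosphorus tribromide, BrP(Br)Br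
Why: PBr3 bromination of a primary allylic alcohol (SN2 on the bromophosphite) at low temperature keeps the 2E geometry and leaves the trisubstituted alkenes alone; no stereocentre is involved.

**Step 2**
Reactants: 2 geranylgeranyl bromide; 3 2-methylphenol (o-cresol)
Product: 6 2-methyl-6-[(2E,6E,10E)-3,7,11,15-tetramethylhexadeca-2,6,10,14-tetraen-1-yl]phenol, via sodium 2-methylphenolate 4 (not isolated), via ortho-allylated cyclohexadienone 5 (not isolated)
Conditions: 3 (3 equiv), NaH (3 equiv), toluene, 0 °C → rt, 1 h; then 2 (1 equiv), rt, 16 h; aq. NH4Cl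
Reagents that add atoms: sodium hydride, [H-].[Na+] (its sodium is in 4 only; nothing from it stays in 6)
Why: Phenoxide ortho-C-allylation: in a non-polar solvent the tight sodium phenoxide ion pair attacks the primary allylic bromide through its free ortho carbon (SN2, E geometry kept) and dienone 5 tautomerises to the phenol; excess cresolate suppresses dialkylation.

**Step 3**
Reactants: 6 2-geranylgeranyl-6-methylphenol
Product: 7 2-methyl-6-[(2E,6E,10E)-3,7,11,15-tetramethylhexadeca-2,6,10,14-tetraen-1-yl]cyclohexa-2,5-diene-1,4-dione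
Conditions: Co(salen) (salcomine, 10 mol %), O2 (1 atm), MeCN, rt, 3–6 h, dark
Reagents that add atoms: dioxygen, O=O
Why: Salcomine/O2 oxidation of a 2,6-dialkylphenol with a free para position gives the p-benzoquinone (phenoxyl radical trapped para by Co-superoxo), a standard entry to prenylquinones that tolerates isolated trisubstituted alkenes.

**Step 4**
Reactants: 7 2-geranylgeranyl-6-methyl-1,4-benzoquinone
Product: 9 (2S)-2,8-dimethyl-2-[(3E,7E)-4,8,12-trimethyltrideca-3,7,11-trien-1-yl]-2H-chromen-6-ol, via vinyl ortho-quinone methide 8 (not isolated)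
Conditions: 3,5-bis(trifluoromethyl)benzyl squaramide of 9-amino-9-deoxy-epi-quinidine or of 9-amino-9-deoxy-epi-quinine (10 mol %, the one that delivers the (S)-chromenol), toluene (0.05 M), 4 Å MS, 25 °C, Ar, dark, 24–48 h; chromatography below 30 °C (isomerisation, nothing is lost)
Reagents that add atoms: none
Why: Proposed new method: catalytic enantioselective prototropic shift/oxa-6π electrocyclisation of an allyl-p-benzoquinone. The squaramide NH pair binds the unhindered C4=O as an oxyanion hole while the quinuclidine removes a C1′–H (vinylogous enolisation), giving o-quinone methide 8 as a contact ion pair whose N+–H hydrogen-bonds the reacting oxygen O1. Disrotatory C–O closure then occurs inside this chiral pair before 8 dissociates; because the 2′E alkene fixes CH3 inside and the chain outside, the catalyst's choice of helix sense fixes the C2 configuration (S required), and proton return to the new phenoxide releases 9 and the catalyst. The racemic background needs heat with simple amines, so it should be slow at 25 °C. Closest known reactions: the racemic Et3N- or pyridine-mediated prenylquinone → chromenol isomerisation, cinchona-squaramide-catalysed intramolecular oxa-Michael cyclisations, and chiral ion-pair or chiral Brønsted-acid-catalysed asymmetric 6π electrocyclisations.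

**Compound list**
1 | (2E,6E,10E)-3,7,11,15-tetramethylhexadeca-2,6,10,14-tetraen-1-ol (geranylgeraniol) | CC(C)=CCC/C(C)=C/CC/C(C)=C/CC/C(C)=C/CO | starting material
2 | (2E,6E,10E)-1-bromo-3,7,11,15-tetramethylhexadeca-2,6,10,14-tetraene | CC(C)=CCC/C(C)=C/CC/C(C)=C/CC/C(C)=C/CBr | intermediate
3 | 2-methylphenol (o-cresol) | Cc1ccccc1O | starting material
4 | sodium 2-methylphenolate | Cc1ccccc1[O-].[Na+] | intermediate
5 | 2-methyl-6-[(2E,6E,10E)-3,7,11,15-tetramethylhexadeca-2,6,10,14-tetraen-1-yl]cyclohexa-2,4-dien-1-one (racemic at C6) | CC(C)=CCC/C(C)=C/CC/C(C)=C/CC/C(C)=C/CC1C=CC=C(C)C1=O | intermediate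
6 | 2-methyl-6-[(2E,6E,10E)-3,7,11,15-tetramethylhexadeca-2,6,10,14-tetraen-1-yl]phenol | CC(C)=CCC/C(C)=C/CC/C(C)=C/CC/C(C)=C/Cc1cccc(C)c1O | intermediate
7 | 2-methyl-6-[(2E,6E,10E)-3,7,11,15-tetramethylhexadeca-2,6,10,14-tetraen-1-yl]cyclohexa-2,5-diene-1,4-dione | CC(C)=CCC/C(C)=C/CC/C(C)=C/CC/C(C)=C/CC1=CC(=O)C=C(C)C1=O | intermediate
8 | (6Z)-4-hydroxy-2-methyl-6-[(2E,6E,10E)-3,7,11,15-tetramethylhexadeca-2,6,10,14-tetraen-1-ylidene]cyclohexa-2,4-dien-1-one | CC(C)=CCC/C(C)=C/CC/C(C)=C/CC/C(C)=C/C=C1/C=C(O)C=C(C)C1=O | intermediate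
9 | (2S)-2,8-dimethyl-2-[(3E,7E)-4,8,12-trimethyltrideca-3,7,11-trien-1-yl]-2H-chromen-6-ol | CC(C)=CCC/C(C)=C/CC/C(C)=C/CC[C@@]1(C)C=Cc2cc(O)cc(C)c2O1 | target

**Totals**
Total steps: 4. Longest linear sequence: 4 (1 → 2 → 6 → 7 → 9).

**Three steps most likely to fail**

Step 4 (the proposed new step). The risks are low ee if closure of 8 escapes the catalyst, sluggish tautomerisation at 25 °C, or erosion by thermal or photochemical ring opening of the product. The fallback uses known chemistry, sets out from 7 and comes back at 9. Quinone 7 is heated in pyridine (110 °C, Ar), the established base-mediated prenylquinone → chromenol isomerisation, to give the racemic chromenol F1. Preparative chiral SFC on an amylose tris(3,5-dimethylphenylcarbamate) phase (CO2/iPrOH) then delivers 9, and the (R)-enantiomer F2 is set aside.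

Step 2. The risks are O-allylation, para-C-allylation and some SN2′ product, which would lower the yield of 6. The fallback sets out from 3 (together with 2) and comes back at 6, replacing phenoxide alkylation by directed metalation. o-Cresol is protected (MOMCl, iPr2NEt, CH2Cl2) as 1-(methoxymethoxy)-2-methylbenzene F3. Ring lithiation ortho to the OMOM group (n-BuLi, TMEDA, Et2O, 0 °C → rt) gives [2-(methoxymethoxy)-3-methylphenyl]lithium F4. Copper-catalysed allylation with 2 (CuBr·SMe2 10 mol %, −78 → 0 °C) gives the MOM ether of 2-geranylgeranyl-6-methylphenol F5. Mild acetal exchange (cat. HCl, MeOH, 40 °C) then returns 6.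

Step 3. The risks are over-oxidation of the polyene chain, radical coupling of the phenol, or partial cyclisation of the quinone on work-up. The fallback sets out from 2 and comes back at 7, carrying the para oxygen from the start instead of installing it by C–H oxygenation. Purchased 4-methoxy-2-methylphenol F6 is converted to its sodium salt (NaH, toluene) and ortho-C-allylated with 2 as in step 2, now with the para position blocked, to give 4-methoxy-2-methyl-6-geranylgeranylphenol F7. Oxidative demethylation with ceric ammonium nitrate (MeCN/H2O, 0 °C) gives 7.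

**Further compounds**
F1 | step 4 | racemic 2,8-dimethyl-2-[(3E,7E)-4,8,12-trimethyltrideca-3,7,11-trien-1-yl]-2H-chromen-6-ol | CC(C)=CCC/C(C)=C/CC/C(C)=C/CCC1(C)C=Cc2cc(O)cc(C)c2O1
F2 | step 4 | (2R)-2,8-dimethyl-2-[(3E,7E)-4,8,12-trimethyltrideca-3,7,11-trien-1-yl]-2H-chromen-6-ol | CC(C)=CCC/C(C)=C/CC/C(C)=C/CC[C@]1(C)C=Cc2cc(O)cc(C)c2O1
F3 | step 2 | 1-(methoxymethoxy)-2-methylbenzene | COCOc1ccccc1C
F4 | step 2 | [2-(methoxymethoxy)-3-methylphenyl]lithium | [Li]c1cccc(C)c1OCOC
F5 | step 2 | 1-(methoxymethoxy)-2-methyl-6-[(2E,6E,10E)-3,7,11,15-tetramethylhexadeca-2,6,10,14-tetraen-1-yl]benzene | CC(C)=CCC/C(C)=C/CC/C(C)=C/CC/C(C)=C/Cc1cccc(C)c1OCOC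
F6 | step 3 | 4-methoxy-2-methylphenol (purchased) | COc1ccc(O)c(C)c1
F7 | step 3 | 4-methoxy-2-methyl-6-[(2E,6E,10E)-3,7,11,15-tetramethylhexadeca-2,6,10,14-tetraen-1-yl]phenol | CC(C)=CCC/C(C)=C/CC/C(C)=C/CC/C(C)=C/Cc1cc(OC)cc(C)c1O
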